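**Retrosynthetic overview**
1. Feature: ring B is a cross-conjugated cyclohexa-2,5-dienone (C6=C7, C8=O, C9=C10) closed on the quaternary C5. With C8 at the ether level it is the 1,4-cyclohexadiene that an alkyne leaves on adding across a C5=C10–C9=C8 diene.
2. Late stage: the C3–O ester bond is cut first (diol + acid); C8=O comes from DDQ oxidation of a bis-allylic C8 ethyl ether; the C11 carbinol comes from a C7 acetyl group and MeMgBr.
3. Key disconnection: C5–C6 and C7–C8, by Diels–Alder addition of but-3-yn-2-one to the ring A dienyl ether.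
4. The diene comes from a ring A vinyl triflate (Suzuki coupling with the ethoxyvinyl boronate), made by anti cuprate addition/triflation of (R)-4-silyloxy-2-methylcyclohexenone, itself from 4-methoxy-3-methylphenol; the acid comes from propargyl alcohol.
5. Ring order: ring A (from the arene) first, ring B second, in the cycloaddition.

Key step: step 8

Numbering used throughout: C1, C2 ring A methylenes; C3 carbinol; C4 CHMe; C5 quaternary CMe; C6=C7; C8 ketone; C9=C10; C11 the carbinol carbon on C7.
Assumption: (Z)-2-methyl-3-(methylsulfanyl)prop-2-enoic acid is taken not to be a catalogue compound and is made in steps 12–14; compounds 1, 9, 11 and 16 are commercial.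

**Route**

Step 1
Reactants: 1 4-methoxy-3-methylphenol
Product: 2 4,4-dimethoxy-3-methylcyclohexa-2,5-dien-1-one
Conditions: PhI(OAc)2, MeOH, 0 °C
Reagents that add atoms: methanol, CO
Why: Oxidative dearomatisation of a para-alkoxyphenol with a hypervalent iodine reagent, in which methanol adds at the methoxy-bearing carbon to give the quinone monoketal; no stereocentre is formed.

Step 2
Reactants: 2 4,4-dimethoxy-3-methylcyclohexa-2,5-dien-1-one
Product: 3 4,4-dimethoxy-3-methylcyclohex-2-en-1-one
Conditions: H2 (1 atm), RhCl(PPh3)3 (5 mol%), benzene, rt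
Reagents that add atoms: none
Why: Homogeneous hydrogenation with RhCl(PPh3)3 is strongly sensitive to alkene substitution, so the cis-disubstituted C5=C6 bond of the cross-conjugated dienone should be saturated while the methyl-bearing trisubstituted C2=C3 bond stays, and the neutral medium avoids loss of methanol and re-aromatisation.

Step 3
Reactants: 3 4,4-dimethoxy-3-methylcyclohex-2-en-1-one
Product: 4 (1R)-4,4-dimethoxy-3-methylcyclohex-2-en-1-ol
Conditions: (S)-2-methyl-CBS-oxazaborolidine (15 mol%), catecholborane, toluene, −78 °C; aq. NaOH work-up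
Reagents that add atoms: none
Why: Corey–Bakshi–Shibata reduction, in which the ketone binds the oxazaborolidine boron anti to the larger alkenyl flank and hydride is delivered to one carbonyl face, so that the (S)-catalyst should give the (R)-allylic alcohol, which becomes C3 of the target.

Step 4
Reactants: 4 (1R)-4,4-dimethoxy-3-methylcyclohex-2-en-1-ol
Product: 5 tert-butyl{[(1R)-4,4-dimethoxy-3-methylcyclohex-2-en-1-yl]oxy}dimethylsilane
Conditions: TBSCl, imidazole, DMF, rt
Reagents that add atoms: tert-butyldimethylsilyl chloride, CC(C)(C)[Si](C)(C)Cl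
Why: Imidazole-promoted silylation of a secondary allylic alcohol, which leaves the carbinol configuration untouched and the ketal intact under the basic conditions.

Step 5
Reactants: 5 tert-butyl{[(1R)-4,4-dimethoxy-3-methylcyclohex-2-en-1-yl]oxy}dimethylsilane
Product: 6 (4R)-4-[(tert-butyldimethylsilyl)oxy]-2-methylcyclohex-2-en-1-one
Conditions: PPTS (cat.), acetone/H2O, rt
Reagents that add atoms: water, O
Why: Acid-catalysed hydrolysis of the allylic dimethyl ketal through its conjugated oxocarbenium ion, under conditions mild enough to keep the secondary TBS ether, unmasks the γ-silyloxy enone.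

Step 6
Reactants: 6 (4R)-4-[(tert-butyldimethylsilyl)oxy]-2-methylcyclohex-2-en-1-one
Product: 8 (3R,4R)-4-[(tert-butyldimethylsilyl)oxy]-2,3-dimethylcyclohex-1-en-1-yl trifluoromethanesulfonate, via lithium enolate 7 (not isolated)
Conditions: Me2CuLi (from CuI and 2 MeLi), Et2O, −78 → −30 °C; then PhNTf2, THF, −30 °C → rt; H2O work-up
Reagents that add atoms: methyllithium, [Li]C (delivered as lithium dimethylcuprate, [Li+].C[Cu-]C); N-phenylbis(trifluoromethanesulfonimide), O=S(=O)(N(c1ccccc1)S(=O)(=O)C(F)(F)F)C(F)(F)F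
Why: Cuprate conjugate addition to the enone β-carbon takes place anti to the neighbouring γ-silyloxy group and so sets the C4 methyl trans to the C3 oxygen, and the regiodefined tetrasubstituted enolate is then O-sulfonylated (enolate trapping as a vinyl triflate).

Step 7
Reactants: 8 (3R,4R)-4-[(tert-butyldimethylsilyl)oxy]-2,3-dimethylcyclohex-1-en-1-yl trifluoromethanesulfonate; 9 (E)-2-(2-ethoxyethenyl)-4,4,5,5-tetramethyl-1,3,2-dioxaborolane
Product: 10 tert-butyl{[(1R,2R)-4-[(E)-2-ethoxyethenyl]-2,3-dimethylcyclohex-3-en-1-yl]oxy}dimethylsilane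
Conditions: Pd(PPh3)4 (5 mol%), K3PO4, THF/H2O, 60 °C; chromatography on Et3N-deactivated silica
Reagents that add atoms: none
Why: Suzuki–Miyaura coupling of a vinyl triflate with an alkenylboronate proceeds with retention at both sp2 carbons and should give the (E)-1-ethoxy diene, while the basic medium preserves the enol ether and the silyl ether.

Step 8
Reactants: 10 tert-butyl{[(1R,2R)-4-[(E)-2-ethoxyethenyl]-2,3-dimethylcyclohex-3-en-1-yl]oxy}dimethylsilane; 11 but-3-yn-2-one
Product: 12 1-[(3S,7R,8R,8aR)-7-[(tert-butyldimethylsilyl)oxy]-3-ethoxy-8,8a-dimethyl-3,5,6,7,8,8a-hexahydronaphthalen-2-yl]ethan-1-one (C7 acetyl, C8 ethoxy, C6=C7 and C9=C10)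
Conditions: 11 (3 equiv, in portions), BHT (cat.), K2CO3 (acid scavenger), toluene, 100 °C, sealed tube
Reagents that add atoms: none
Why: Thermal normal-electron-demand Diels–Alder reaction, a concerted but asynchronous [4+2] cycloaddition of the 1-ethoxy diene C8=C9–C10=C5 with the ynone, of the same type as the known additions of acetylenic ketones and esters to 1-alkoxy dienes and to 2-methyl-1-vinylcyclohexenes. Ring B closes in one suprafacial six-centre event in which C5–C6 and C7–C8 form together, leaving the C6=C7 and C9=C10 bonds of a 1,4-cyclohexadiene. The regiochemistry needed is secured by the C8 ethoxy group, which puts the largest HOMO coefficient on C5, so that the unsubstituted alkyne carbon (largest LUMO coefficient, smallest end) bonds to the hindered C5 and the acetyl-bearing carbon to C8. The facial selectivity needed at C5 is secured by the C4 methyl group: A(1,2) strain with the C5 methyl, reinforced by the s-cis diene geometry, holds it pseudoaxial, and the alkyne should add anti to it through a chair-like ring A, as in the anti alkylation of 2,3-dimethylcyclohexanone enolates; the C3 silyloxy group, one carbon further away on the attacked face, is expected to be the weaker influence. C8 follows from the (E)-enol ether geometry (ethoxy cis to C4 across ring B) and is erased in step 10. Because C5 becomes quaternary the adduct cannot aromatise by loss of ethanol.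

Step 9
Reactants: 12 the acetyl cycloadduct
Product: 13 2-[(3S,7R,8R,8aR)-7-[(tert-butyldimethylsilyl)oxy]-3-ethoxy-8,8a-dimethyl-3,5,6,7,8,8a-hexahydronaphthalen-2-yl]propan-2-ol
Conditions: MeMgBr, anhydrous CeCl3, THF, −78 → 0 °C; pH 7 aqueous work-up
Reagents that add atoms: methylmagnesium bromide, C[Mg]Br
Why: Cerium-promoted Grignard 1,2-addition to the acetyl carbonyl, in which the oxophilic and weakly basic reagent suppresses enolisation and conjugate addition, and no second carbonyl competes because C8 is still an ether.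

Step 10
Reactants: 13 the C11 carbinol with the C8 ethyl ether
Product: 14 (4aR,5R,6R)-6-[(tert-butyldimethylsilyl)oxy]-3-(2-hydroxypropan-2-yl)-4a,5-dimethyl-5,6,7,8-tetrahydronaphthalen-2(4aH)-one
Conditions: DDQ (1.3 equiv), CH2Cl2/pH 7 aqueous buffer, 0 °C
Reagents that add atoms: water, O
Why: DDQ oxidation of an allylic ether, in which hydride is abstracted from the doubly allylic, oxygen-bearing C8–H to give an ethoxy-pentadienyl cation that cannot aromatise at quaternary C5, water adds at C8 and the hemiketal loses ethanol to give the cross-conjugated dienone, erasing the C8 stereocentre.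

Step 11
Reactants: 14 the silyl-protected dienone
Product: 15 (4aR,5R,6R)-6-hydroxy-3-(2-hydroxypropan-2-yl)-4a,5-dimethyl-5,6,7,8-tetrahydronaphthalen-2(4aH)-one
Conditions: HF·pyridine, pyridine, THF, 0 °C → rt
Reagents that add atoms: none
Why: Fluoride-driven cleavage of the silyl ether (Si–F bond formation) under buffered conditions that the dienone and the tertiary carbinol should tolerate, with the C3 configuration retained because only the O–Si bond breaks.

Step 12
Reactants: 16 prop-2-yn-1-ol
Product: 18 (2Z)-3-iodo-2-methylprop-2-en-1-ol, via alkenylmagnesium alkoxide 17 (not isolated)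
Conditions: MeMgBr (3 equiv), CuI (10 mol%), THF, −10 °C → rt; then I2, −30 °C → rt; H2O work-up
Reagents that add atoms: methylmagnesium bromide, C[Mg]Br; iodine, II
Why: Copper-catalysed anti-carbomagnesiation of a propargylic alcohol places methyl on C2 and magnesium on C3 trans to it within a five-membered magnesium alkoxide chelate, and iodinolysis with retention gives the (Z)-vinyl iodide.

Step 13
Reactants: 18 (2Z)-3-iodo-2-methylprop-2-en-1-ol
Product: 20 (2Z)-3-iodo-2-methylprop-2-enoic acid, via enal 19 (not isolated)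
Conditions: TEMPO (cat.), NaOCl (cat.), NaClO2, MeCN/phosphate buffer (pH 6.7), 35 °C
Reagents that add atoms: sodium chlorite, [Na+].[O-]Cl=O
Why: Oxoammonium-catalysed oxidation of the allylic alcohol to the enal is followed in the same flask by chlorite (Pinnick-type) oxidation to the acid, so the Z-enal should be consumed at near-neutral pH before it can isomerise.

Step 14
Reactants: 20 (2Z)-3-iodo-2-methylprop-2-enoic acid
Product: 21 (2Z)-2-methyl-3-(methylsulfanyl)prop-2-enoic acid
Conditions: NaSMe (2.2 equiv), CuI (10 mol%), 1,10-phenanthroline (20 mol%), DMF, 0 °C → rt; then aq. HCl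
Reagents that add atoms: sodium methanethiolate, [Na+].[S-]C
Why: Ullmann-type copper-catalysed C–S coupling of a vinyl iodide with a thiolate proceeds with retention of alkene geometry, and the carboxylate form of the substrate disfavours the reversible thiolate conjugate addition that would scramble the Z-alkene.

Step 15
Reactants: 15 the C3,C11-diol dienone; 21 (2Z)-2-methyl-3-(methylsulfanyl)prop-2-enoic acid
Product: 22 (1R,2R,8aR)-7-(2-hydroxypropan-2-yl)-1,8a-dimethyl-6-oxo-1,2,3,4,6,8a-hexahydronaphthalen-2-yl (2Z)-2-methyl-3-(methylsulfanyl)prop-2-enoate (CNP0150028.1)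
Conditions: EDC·HCl, DMAP (0.3 equiv), CH2Cl2, 0 °C → rt
Reagents that add atoms: none
Why: Steglich esterification, in which carbodiimide activation and DMAP acyl transfer acylate the equatorial secondary C3 hydroxyl with retention at C3, while the hindered, hydrogen-bonded tertiary C11 hydroxyl should not compete and the low temperature limits Z to E isomerisation of the acyl unit.

**Compound list**
1 | 4-methoxy-3-methylphenol | COc1ccc(O)cc1C | starting material
2 | 4,4-dimethoxy-3-methylcyclohexa-2,5-dien-1-one | COC1(OC)C=CC(=O)C=C1C | intermediate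
3 | 4,4-dimethoxy-3-methylcyclohex-2-en-1-one | COC1(OC)CCC(=O)C=C1C | intermediate
4 | (1R)-4,4-dimethoxy-3-methylcyclohex-2-en-1-ol | O[C@H]1C=C(C)C(OC)(OC)CC1 | intermediate
5 | tert-butyl{[(1R)-4,4-dimethoxy-3-methylcyclohex-2-en-1-yl]oxy}dimethylsilane | CC(C)(C)[Si](C)(C)O[C@H]1C=C(C)C(OC)(OC)CC1 | intermediate
6 | (4R)-4-[(tert-butyldimethylsilyl)oxy]-2-methylcyclohex-2-en-1-one | CC(C)(C)[Si](C)(C)O[C@H]1C=C(C)C(=O)CC1 | intermediate
7 | lithium (3R,4R)-4-[(tert-butyldimethylsilyl)oxy]-2,3-dimethylcyclohex-1-en-1-olate | [Li+].[O-]C1=C(C)[C@@H](C)[C@H](O[Si](C)(C)C(C)(C)C)CC1 | intermediate (not isolated)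
8 | (3R,4R)-4-[(tert-butyldimethylsilyl)oxy]-2,3-dimethylcyclohex-1-en-1-yl trifluoromethanesulfonate | O=S(=O)(OC1=C(C)[C@@H](C)[C@H](O[Si](C)(C)C(C)(C)C)CC1)C(F)(F)F | intermediate
9 | (E)-2-(2-ethoxyethenyl)-4,4,5,5-tetramethyl-1,3,2-dioxaborolane | CCO/C=C/B1OC(C)(C)C(C)(C)O1 | starting material
10 | tert-butyl{[(1R,2R)-4-[(E)-2-ethoxyethenyl]-2,3-dimethylcyclohex-3-en-1-yl]oxy}dimethylsilane | CCO/C=C/C1=C(C)[C@@H](C)[C@H](O[Si](C)(C)C(C)(C)C)CC1 | intermediate
11 | but-3-yn-2-one | CC(=O)C#C | starting material
12 | 1-[(3S,7R,8R,8aR)-7-[(tert-butyldimethylsilyl)oxy]-3-ethoxy-8,8a-dimethyl-3,5,6,7,8,8a-hexahydronaphthalen-2-yl]ethan-1-one | CC(C)(C)[Si](C)(C)O[C@@H]1CCC2=C[C@H](OCC)C(C(C)=O)=C[C@]2(C)[C@H]1C | intermediate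
13 | 2-[(3S,7R,8R,8aR)-7-[(tert-butyldimethylsilyl)oxy]-3-ethoxy-8,8a-dimethyl-3,5,6,7,8,8a-hexahydronaphthalen-2-yl]propan-2-ol | CC(C)(C)[Si](C)(C)O[C@@H]1CCC2=C[C@H](OCC)C(C(C)(C)O)=C[C@]2(C)[C@H]1C | intermediate
14 | (4aR,5R,6R)-6-[(tert-butyldimethylsilyl)oxy]-3-(2-hydroxypropan-2-yl)-4a,5-dimethyl-5,6,7,8-tetrahydronaphthalen-2(4aH)-one | CC(C)(C)[Si](C)(C)O[C@@H]1CCC2=CC(=O)C(C(C)(C)O)=C[C@]2(C)[C@H]1C | intermediate
15 | (4aR,5R,6R)-6-hydroxy-3-(2-hydroxypropan-2-yl)-4a,5-dimethyl-5,6,7,8-tetrahydronaphthalen-2(4aH)-one | O[C@@H]1CCC2=CC(=O)C(C(C)(C)O)=C[C@]2(C)[C@H]1C | intermediate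
16 | prop-2-yn-1-ol | C#CCO | starting material
17 | bromomagnesium (2Z)-3-(bromomagnesio)-2-methylprop-2-en-1-olate | Br[Mg]/C=C(/C)CO[Mg]Br | intermediate (not isolated)
18 | (2Z)-3-iodo-2-methylprop-2-en-1-ol | I/C=C(/C)CO | intermediate
19 | (2Z)-3-iodo-2-methylprop-2-enal | I/C=C(/C)C=O | intermediate (not isolated)
20 | (2Z)-3-iodo-2-methylprop-2-enoic acid | I/C=C(/C)C(=O)O | intermediate
21 | (2Z)-2-methyl-3-(methylsulfanyl)prop-2-enoic acid | CS/C=C(/C)C(=O)O | intermediate
22 | (1R,2R,8aR)-7-(2-hydroxypropan-2-yl)-1,8a-dimethyl-6-oxo-1,2,3,4,6,8a-hexahydronaphthalen-2-yl (2Z)-2-methyl-3-(methylsulfanyl)prop-2-enoate | CS/C=C(/C)C(=O)O[C@@H]1CCC2=CC(=O)C(C(C)(C)O)=C[C@]2(C)[C@H]1C | target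

**Step count and risks**
Total: 15 steps. Longest linear sequence: 12 steps (steps 1–11 and 15, from 1).

Steps most likely to fail:

1. Step 8. Bond formation at the tetrasubstituted C5 terminus, whose s-cis diene is destabilised by the inside methyl group, may be slower than thermal polymerisation of the ynone. Addition syn to the C4 methyl through the diequatorial half-chair may also compete and erode the C5 configuration.
 Fallback (conjugate addition–annulation in place of the cycloaddition; sets out from 6, returns at 14): 6 is treated with Me2CuLi as in step 6 and the enolate 7 is intercepted with 3-(trimethylsilyl)but-3-en-2-one. This should give (2R,3R,4R)-4-[(tert-butyldimethylsilyl)oxy]-2,3-dimethyl-2-[3-oxo-2-(trimethylsilyl)butyl]cyclohexan-1-one F1, with C5 alkylated anti to the C4 methyl. KOH in MeOH removes the C-silyl group and closes ring B by aldol condensation (Robinson annulation) to the octalone (4aR,5R,6R)-6-[(tert-butyldimethylsilyl)oxy]-4a,5-dimethyl-4,4a,5,6,7,8-hexahydronaphthalen-2(3H)-one F2. Deprotonation at C7 with LDA (LiN(iPr)2, THF, −78 °C) and addition to acetone gives the aldol adduct (4aR,5R,6R)-6-[(tert-butyldimethylsilyl)oxy]-3-(2-hydroxypropan-2-yl)-4a,5-dimethyl-4,4a,5,6,7,8-hexahydronaphthalen-2(3H)-one F3. Dehydrogenation across C6–C7 with DDQ in hot dioxane, the usual 4-en-3-one to 1,4-dien-3-one conversion, gives 14, after which steps 11 and 15 follow.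

2. Step 15. Activation of the push–pull (β-thio) acyl unit lowers the barrier to rotation about its C=C bond, so Z to E isomerisation may accompany a slow acyl transfer to the C3 hydroxyl.
 Fallback (sulfur introduced after the acyl transfer; sets out from 15 and 20, returns at 22): 15 is esterified under the same carbodiimide conditions with the iodo acid 20, whose acyl unit is not a push–pull system. This should give (1R,2R,8aR)-7-(2-hydroxypropan-2-yl)-1,8a-dimethyl-6-oxo-1,2,3,4,6,8a-hexahydronaphthalen-2-yl (2Z)-3-iodo-2-methylprop-2-enoate F4. NaSMe (1 equiv, THF, −20 °C) then replaces iodide by addition–elimination with retention of geometry and gives 22 directly.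

3. Step 14. Reversible thiolate addition to the product or slow turnover of the carboxylate substrate at copper may erode the Z geometry or stall the substitution.
 Fallback (sulfur introduced by electrophilic trapping of the carbomagnesiation intermediate; sets out from 16, returns at 21): 16 is carbomagnesiated as in step 12 and the alkenylmagnesium alkoxide 17 is quenched with dimethyl disulfide instead of iodine. This should give (2Z)-2-methyl-3-(methylsulfanyl)prop-2-en-1-ol F5 with retention at the C–Mg bond. MnO2 in CH2Cl2 gives (2Z)-2-methyl-3-(methylsulfanyl)prop-2-enal F6, and Pinnick oxidation (NaClO2, NaH2PO4, 2-methyl-2-butene, tBuOH/H2O) gives 21.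

**Further compounds**
F1 | step 8 | (2R,3R,4R)-4-[(tert-butyldimethylsilyl)oxy]-2,3-dimethyl-2-[3-oxo-2-(trimethylsilyl)butyl]cyclohexan-1-one | CC(=O)C([Si](C)(C)C)C[C@@]1(C)C(=O)CC[C@@H](O[Si](C)(C)C(C)(C)C)[C@@H]1C
F2 | step 8 | (4aR,5R,6R)-6-[(tert-butyldimethylsilyl)oxy]-4a,5-dimethyl-4,4a,5,6,7,8-hexahydronaphthalen-2(3H)-one | CC(C)(C)[Si](C)(C)O[C@@H]1CCC2=CC(=O)CC[C@]2(C)[C@H]1C
F3 | step 8 | (4aR,5R,6R)-6-[(tert-butyldimethylsilyl)oxy]-3-(2-hydroxypropan-2-yl)-4a,5-dimethyl-4,4a,5,6,7,8-hexahydronaphthalen-2(3H)-one (C3 epimers) | CC(C)(C)[Si](C)(C)O[C@@H]1CCC2=CC(=O)C(C(C)(C)O)C[C@]2(C)[C@H]1C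
F4 | step 15 | (1R,2R,8aR)-7-(2-hydroxypropan-2-yl)-1,8a-dimethyl-6-oxo-1,2,3,4,6,8a-hexahydronaphthalen-2-yl (2Z)-3-iodo-2-methylprop-2-enoate | I/C=C(/C)C(=O)O[C@@H]1CCC2=CC(=O)C(C(C)(C)O)=C[C@]2(C)[C@H]1C
F5 | step 14 | (2Z)-2-methyl-3-(methylsulfanyl)prop-2-en-1-ol | CS/C=C(/C)CO
F6 | step 14 | (2Z)-2-methyl-3-(methylsulfanyl)prop-2-enal | CS/C=C(/C)C=O
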